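**Structural features**

The target is a (2S)-flavan: a chroman (benzo ring A fused to pyran ring C) with a 5-hydroxy-2-methoxyphenyl group (ring B) on C2, a free hydroxyl on C7 and a 1,3-diarylpropyl chain on C6. The chain carbon on C6 (Cα) is an R-configured diarylalkyl methine carrying the 4-hydroxyphenyl ring D; Cβ and Cγ are methylenes, and Cγ ends in the 4-hydroxy-2-methoxyphenyl ring E. The two stereocentres, C2 and Cα, lie six bonds apart across ring A, so neither can direct the other and each needs its own reagent or catalyst control. Fragile points are the four electron-rich phenols, the doubly benzylic Cα–H, and the C2–O1 bond, an ortho-methoxybenzylic aryl ether that can ionise in acid with loss of configuration. The real difficulty is Cα: a methine between two oxygenated aryl rings of similar size, with no neighbouring functional group to steer an asymmetric bond formation. A second problem is telling six phenolic oxygens apart, two of which must end as methyl ethers. The route uses the fact that Cα is ortho to O7: Cα, Cβ, Cγ and O7, together with C6 and C7, map onto a 2,4-diarylchroman ring whose Cγ–O7 bond is a 2,4-dioxygenated benzylic ether and can be cut again.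

**Logic of the disconnections**

20 ⇒ 19. The three phenolic O–H bonds of rings B, D and E are replaced by O–CH2Ph. This leaves one free phenol (O7) in 19 and allows every earlier step to be run on non-oxidisable ethers. The forward step must cleave three O–benzyl bonds without touching C2–O1 or Cα–H, which calls for neutral hydrogenolysis.

19 ⇒ 18. The Cγ–O7 bond is re-formed in the retrosynthetic sense. This turns the acyclic Cα methine into a ring member that a cycloaddition can create, and it masks O7 while ring E is methylated. The forward step must break Cγ–O7 and no other benzylic C–O bond; the 2,4-dioxygenated ring E on Cγ, against the singly ortho-activated ring B on C2, provides the margin.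

18 ⇒ 17. The ring E O–CH3 bond is cut. The free phenol is needed as the hydrogen-bond handle in the cycloaddition, so methylation has to come afterwards. It is unambiguous because 17 has only this one free hydroxyl.

17 ⇒ 14 + 15 (through 16). Cα–Cβ and Cγ–O7 are cut in a retro-[4+2] sense. This removes one ring, two skeletal bonds and both new stereocentres, and leaves a benzhydrol and a vinylphenol of roughly half the size. The forward step must generate 16 under acid mild enough to spare C2–O1 and must control the face of attack at Cα; Cγ is sacrificial, so its configuration is irrelevant.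

15 ⇒ 2 and 2 ⇒ 1. The vinyl C=C is cut back to the aldehyde, and the 4-O–benzyl bond back to the diphenol. Compound 2 is also the ring A building block of the flavan, so one intermediate serves twice. The forward steps need selective alkylation of the non-chelated hydroxyl and a methylenation that tolerates a free phenol.

14 ⇒ 11 + 12 (through 13). The Cα–ring D bond is cut. The carbinol configuration does not matter because Cα becomes planar in 16. The forward step is an aryl-metal addition to a salicylaldehyde and needs an extra equivalent of 13 for the phenol.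

11 ⇒ 10 ⇒ 9. The C6–CHO bond and, before it, the O7–H are traced back to a 7-benzyl ether. Keeping O7 benzylated up to this point lets the whole flavan construction run with a single free phenol. The forward steps need formylation at C6 (para to O1, ortho to O7) and not at C8, then removal of only the benzyl group that sits ortho to the new carbonyl.

9 ⇒ 8 ⇒ 7. The O1–C2 bond is cut to a phenol and a secondary benzylic alcohol, and the carbinol C–H back to a ketone. The C2 configuration therefore comes from a catalytic ketone reduction followed by a closure with inversion. The reduction must tolerate a free phenol, so transfer hydrogenation is chosen over a borane reagent.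

7 ⇒ 6 ⇒ 2 + 5. The C3–C4 single bond is traced to an enone C=C, and that to an aldol union of an aldehyde and a methyl ketone. The forward steps need a condensation that works on a phenoxide-deactivated aldehyde and an alkene hydrogenation that spares two benzyl ethers and the aryl ketone.

5 ⇒ 4 ⇒ 3. The O–CH3 and O–CH2Ph bonds of ring B are cut back to the diphenol. The chelated 2-hydroxyl reacts last, which fixes the order: benzylation first, methylation second.

**Other disconnections considered**

Alternative 1: The cut removes ring A altogether (C5–C6, C6–C7, C8–C8a and C4a–C8a). It leaves the α-diazo enone A1, which already carries both side chains and both stereocentres, and (triisopropylsilyloxy)acetylene A2. In the forward sense, irradiation of A1 would trigger a Wolff rearrangement to a vinylketene, and A2 would add in a [2+2] sense. Four-electron opening of the cyclobutenone, six-electron closure and tautomerisation would then give phenol A3. Cleavage of the secondary silyl ether, Mitsunobu closure of ring C on the free C8a–OH, desilylation at O7 and debenzylation would finish.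
- In its favour: the substitution pattern of ring A is fixed by the connectivity of A1 and A2, so no aromatic substitution has to be steered. This is better than the chosen plan, which relies on regioselective formylation in step 8.
- O7 and O8a emerge differentiated, which is equal to the chosen plan.
- No benzylic ether has to be cut selectively at the end, which is better than step 14.
- Against it: Cα has to be made beforehand in an acyclic fragment by a separate asymmetric reaction, so the key step does nothing for the hardest stereocentre.
- In A1, Cα sits next to the diazo carbon, where a 1,2-hydrogen shift in the carbene could compete with the rearrangement.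
- A1 requires diazo transfer onto a hindered α-branched ketone, and A2 is a sensitive reagent.
- C2 would still need the same reduction and Mitsunobu pair.
- Comparison: mechanistically it is a neutral pericyclic cascade, gentler than the acid-mediated steps 12 and 14, but it creates no stereocentre. In step count it would be clearly longer, since two enantioenriched chains must be built and joined before the ring is formed.

Alternative 2: The cut is C4–C4a of ring C. In the forward sense Ph3PAuNTf2 would activate the terminal alkyne of the aryl propargyl ether A4, and C4a would attack in a 6-endo-dig hydroarylation to give the 2H-chromene A5. One hydrogenation would then saturate C3=C4 and remove all benzyl groups.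
- In its favour: the closure is catalytic and atom-economic.
- O7 can stay benzylated from start to finish, which is better than the chosen plan, where O7 has to be unmasked in step 9.
- The final hydrogenation does double duty: equal to step 15 in step economy, and no counterpart of step 14 is needed.
- Against it: the stereocentre of A4 is benzylic, propargylic and bonded to an aryloxy leaving group. Ionisation or propargyl Claisen-type pathways under cationic gold threaten its configuration more than the Mitsunobu step 7 threatens C2.
- Making A4 enantiopure needs an SN2 etherification at exactly such a centre.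
- Attack must occur at C4a and not at C8, and 6-endo closure must beat 5-exo closure.
- Cα again has to come from an earlier, separate asymmetric step, so the alternative solves the easier stereocentre and leaves the harder one.
- Comparison: structurally it opens ring C and makes no use of the ortho relationship between Cα and O7. Mechanistically it is π-acid catalysis on a configurationally labile substrate, against a Brønsted acid cycloaddition in which the catalyst itself sets Cα. Once the Cα-bearing phenol is counted, the length would probably be comparable.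

Alternative 3: The cut is C4a–C5 and C7–C8 of ring A, which is assembled at the oxidation level of a cyclohexane-1,3-dione from methyl ketone A6 and 2-methylene ester A7. In the forward sense KOtBu would form the internal enolate of A6, which adds to A7 (Michael), and the methyl carbon would then close onto the ester (Claisen) to give dione A8. Dehydrogenation to the resorcinol, silyl ether removal, Mitsunobu closure and debenzylation would follow.
- In its favour: two fragments of similar size are joined, which is better convergence than the chosen plan.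
- The base is cheap and no precious metal is needed in the key step.
- After aromatisation only the C8a–OH can close a six-membered ring, so the two oxygens are distinguished without protecting groups, which is equal to the chosen plan.
- Against it: the methyl side of A6 is the kinetically favoured enolate, and a reversed order of the two bond formations would give an isomeric dione.
- Cα in A7 is allylic, benzylic and γ to the ester, so alkoxide can shift the double bond into conjugation and erase the stereocentre.
- A8 has to be dehydrogenated under conditions that spare benzyl ethers, the silyl ether and the benzylic positions, an oxidation the chosen plan does not need.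
- Both stereocentres are again made beforehand.
- Comparison: structurally it builds the arene; mechanistically it is anionic and under thermodynamic control with a base-labile stereocentre, against catalyst control under weak acid. In step count it would be longer because of the fragment syntheses and the aromatisation.

Key step: step 12

Assumption: the (R)-phosphoric acid is written for step 12 by analogy with the face selection of the parent reaction; should a trial on 14 show the opposite sense at Cα, the (S)-antipode is used with no other change.

**Route**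

Step 1
Reactants: 1 2,4-dihydroxybenzaldehyde
Product: 2 4-(benzyloxy)-2-hydroxybenzaldehyde
Conditions: BnBr (1.05 equiv), NaHCO3, KI (cat.), MeCN, 80 °C
Reagents that add atoms: benzyl bromide, BrCc1ccccc1
Why: Williamson etherification; the 4-OH (para to the formyl group) is the more acidic and is not hydrogen-bonded, whereas the 2-OH is held in a chelate with the carbonyl, so a weak base should give the 4-monoether.

Step 2
Reactants: 3 1-(2,5-dihydroxyphenyl)ethanone
Product: 4 1-[5-(benzyloxy)-2-hydroxyphenyl]ethanone
Conditions: BnBr (1.05 equiv), K2CO3, acetone, reflux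
Reagents that add atoms: benzyl bromide, BrCc1ccccc1
Why: Williamson etherification; the 2-OH is chelated to the acetyl carbonyl and poorly nucleophilic, so the 5-OH should be alkylated selectively.

Step 3
Reactants: 4 1-[5-(benzyloxy)-2-hydroxyphenyl]ethanone
Product: 5 1-[5-(benzyloxy)-2-methoxyphenyl]ethanone
Conditions: MeI (3 equiv), K2CO3, DMF, 50 °C
Reagents that add atoms: iodomethane, CI
Why: Williamson methylation of the remaining chelated phenol, which needs a polar aprotic solvent and mild heating; no other nucleophilic site is present.

Step 4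
Reactants: 2 4-(benzyloxy)-2-hydroxybenzaldehyde; 5 1-[5-(benzyloxy)-2-methoxyphenyl]ethanone
Product: 6 (E)-3-[4-(benzyloxy)-2-hydroxyphenyl]-1-[5-(benzyloxy)-2-methoxyphenyl]prop-2-en-1-one
Conditions: KOH (50% aq., 6 equiv), EtOH, rt, 48 h; then AcOH to pH 6, 0 °C
Reagents that add atoms: none
Why: Claisen–Schmidt condensation; excess hydroxide and a long reaction time compensate for the phenoxide-deactivated aldehyde, and E1cB dehydration should give the E-enone. Acidification is kept mild so that the 2-hydroxychalcone does not close to a flavylium salt.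

Step 5
Reactants: 6 (E)-3-[4-(benzyloxy)-2-hydroxyphenyl]-1-[5-(benzyloxy)-2-methoxyphenyl]prop-2-en-1-one
Product: 7 3-[4-(benzyloxy)-2-hydroxyphenyl]-1-[5-(benzyloxy)-2-methoxyphenyl]propan-1-one
Conditions: H2 (1 atm), 10% Pd/C, Ph2S (0.01 equiv), EtOAc, rt
Reagents that add atoms: none
Why: Heterogeneous hydrogenation on sulfide-poisoned Pd/C should saturate the conjugated alkene while benzyl ether hydrogenolysis and aryl ketone reduction are suppressed.

Step 6
Reactants: 7 3-[4-(benzyloxy)-2-hydroxyphenyl]-1-[5-(benzyloxy)-2-methoxyphenyl]propan-1-one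
Product: 8 5-(benzyloxy)-2-{(3R)-3-[5-(benzyloxy)-2-methoxyphenyl]-3-hydroxypropyl}phenol
Conditions: RuCl(p-cymene)[(R,R)-TsDPEN] (1 mol%), HCO2H/Et3N (5:2), EtOAc, 40 °C
Reagents that add atoms: none
Why: Noyori–Ikariya asymmetric transfer hydrogenation; the (R,R)-catalyst delivers hydride to the face of an aryl alkyl ketone that gives the (R)-1-arylalkanol, through the CH/π contact between the η6-arene and the ketone aryl group. The free phenol is tolerated in formic acid/triethylamine, unlike with borane reagents.

Step 7
Reactants: 8 5-(benzyloxy)-2-{(3R)-3-[5-(benzyloxy)-2-methoxyphenyl]-3-hydroxypropyl}phenol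
Product: 9 (2S)-7-(benzyloxy)-2-[5-(benzyloxy)-2-methoxyphenyl]chromane
Conditions: PPh3, DIAD, THF (0.02 M), 0 °C → rt
Reagents that add atoms: none
Why: Intramolecular Mitsunobu etherification; the phenol displaces the oxyphosphonium in a 6-exo-tet SN2 closure with inversion, turning the (R)-carbinol into (S)-C2. Low temperature and dilution favour the bimolecular-type displacement over ionisation.

Step 8
Reactants: 9 (2S)-7-(benzyloxy)-2-[5-(benzyloxy)-2-methoxyphenyl]chromane
Product: 10 (2S)-7-(benzyloxy)-2-[5-(benzyloxy)-2-methoxyphenyl]chromane-6-carbaldehyde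
Conditions: POCl3 (1.5 equiv), DMF, 0 → 60 °C; then aq. NaOAc
Reagents that add atoms: N,N-dimethylformamide, CN(C)C=O; water, O
Why: Vilsmeier–Haack formylation; C6 is para to O1 and ortho to O7, C8 between the two oxygens is hindered, and ring B (a hydroquinone diether) is far less nucleophilic than the resorcinol-type ring A.

Step 9
Reactants: 10 (2S)-7-(benzyloxy)-2-[5-(benzyloxy)-2-methoxyphenyl]chromane-6-carbaldehyde
Product: 11 (2S)-2-[5-(benzyloxy)-2-methoxyphenyl]-7-hydroxychromane-6-carbaldehyde
Conditions: MgBr2·OEt2 (3 equiv), PhMe/Et2O, 70 °C; then cold 1 M HCl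
Reagents that add atoms: none
Why: Chelation-controlled ether cleavage; magnesium bridges the formyl oxygen and the ortho ether oxygen, and bromide attacks the activated benzyl CH2 (SN2). The ring B benzyl and methyl ethers have no neighbouring carbonyl and should stay.

Step 10
Reactants: 11 (2S)-2-[5-(benzyloxy)-2-methoxyphenyl]-7-hydroxychromane-6-carbaldehyde; 12 1-(benzyloxy)-4-bromobenzene
Product: 14 (2S)-2-[5-(benzyloxy)-2-methoxyphenyl]-6-{[4-(benzyloxy)phenyl](hydroxy)methyl}chroman-7-ol (both carbinol epimers), via 4-(benzyloxy)phenylmagnesium bromide 13 (not isolated)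
Conditions: 12, Mg, I2 (cat.), THF, reflux; then 11, THF, 0 °C → rt (3 equiv of 13); aq. NH4Cl, 0 °C
Reagents that add atoms: none
Why: Grignard addition to a salicylaldehyde; the first equivalent of 13 deprotonates the phenol and the second adds to the chelated aldehyde. No stereocontrol is needed because the carbinol carbon becomes planar in step 12; the acid-sensitive product is quenched cold and used without delay.

Step 11
Reactants: 2 4-(benzyloxy)-2-hydroxybenzaldehyde
Product: 15 5-(benzyloxy)-2-ethenylphenol
Conditions: Ph3PCH3Br (2.5 equiv), KOtBu (2.5 equiv), THF, 0 °C → rt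
Reagents that add atoms: methyltriphenylphosphonium bromide, C[P+](c1ccccc1)(c1ccccc1)c1ccccc1.[Br-]
Why: Wittig methylenation; excess ylide is used because the phenol consumes one equivalent. The vinylphenol is prepared fresh and kept cold to avoid polymerisation.

Step 12
Reactants: 14 (2S)-2-[5-(benzyloxy)-2-methoxyphenyl]-6-{[4-(benzyloxy)phenyl](hydroxy)methyl}chroman-7-ol (both carbinol epimers); 15 5-(benzyloxy)-2-ethenylphenol
Product: 17 (2S,4R,8S)-2-[4-(benzyloxy)-2-hydroxyphenyl]-8-[5-(benzyloxy)-2-methoxyphenyl]-4-[4-(benzyloxy)phenyl]-3,4,7,8-tetrahydro-2H,6H-pyrano[3,2-g]chromene (cis-2,4-diaryl dihydropyran fused on C6–C7 of the flavan), via ortho-quinone methide 16 (not isolated)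
Conditions: (R)-3,3'-bis(2,4,6-triisopropylphenyl)-1,1'-binaphthyl-2,2'-diyl hydrogen phosphate (10 mol%), 15 (1.5 equiv), PhMe, 4 Å MS, 0 °C → rt
Reagents that add atoms: none
Why: The phosphoric acid protonates the benzylic hydroxyl of 14, and water leaves with the help of O7 and, through ring A, of O1 para to the carbinol carbon; both carbinol epimers converge on the planar E-configured ortho-quinone methide 16, which stays hydrogen-bonded to the phosphate through its carbonyl oxygen. The CH2 terminus of 15, held by the same phosphate through its phenolic OH, adds to the methide carbon (Cα–Cβ), and the 2,4-dioxygenated benzylic cation developing at Cγ is captured by O7 (Cγ–O7), an asynchronous inverse-electron-demand oxa-Diels–Alder reaction. The closest known reaction type is the chiral phosphoric acid-catalysed [4+2] cycloaddition of ortho-hydroxybenzhydrols with ortho-hydroxystyrenes to cis-2,4-diarylchromans. The one new ring, a dihydropyran on C6–C7, closes in a [4+2] mode (O7, C7, C6 and Cα from 16, Cβ and Cγ from 15), the C–O bond forming last as a 6-endo capture of the cation. Cα is set by the catalyst, whose 2,4,6-triisopropylphenyl groups shield one face of the bound methide; Cγ follows from the endo-type arrangement that places both aryl groups cis, and it is sacrificial, so only the face at Cα matters. The C2 centre lies six bonds from Cα and should cause little matching or mismatching. The step needs ionisation of the benzhydrol without opening the C2–O1 ether, which the weak acid and the far greater stabilisation of 16 should secure, and attack by the CH2 terminus only, which the para-benzyloxy and ortho-hydroxy groups of 15 secure by polarising the alkene.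

Step 13
Reactants: 17 (2S,4R,8S)-2-[4-(benzyloxy)-2-hydroxyphenyl]-8-[5-(benzyloxy)-2-methoxyphenyl]-4-[4-(benzyloxy)phenyl]-3,4,7,8-tetrahydro-2H,6H-pyrano[3,2-g]chromene
Product: 18 (2S,4R,8S)-2-[4-(benzyloxy)-2-methoxyphenyl]-8-[5-(benzyloxy)-2-methoxyphenyl]-4-[4-(benzyloxy)phenyl]-3,4,7,8-tetrahydro-2H,6H-pyrano[3,2-g]chromene
Conditions: MeI (5 equiv), K2CO3, DMF, 0 °C → rt
Reagents that add atoms: iodomethane, CI
Why: Williamson methylation of the only free phenol; O7 is locked in the temporary ring, so ring E alone is methylated. The temperature is kept at or below rt so that the ortho-phenoxide is alkylated before it can expel O7 by an E1cB ring opening.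

Step 14
Reactants: 18 (2S,4R,8S)-2-[4-(benzyloxy)-2-methoxyphenyl]-8-[5-(benzyloxy)-2-methoxyphenyl]-4-[4-(benzyloxy)phenyl]-3,4,7,8-tetrahydro-2H,6H-pyrano[3,2-g]chromene
Product: 19 (2S)-2-[5-(benzyloxy)-2-methoxyphenyl]-6-{(1R)-3-[4-(benzyloxy)-2-methoxyphenyl]-1-[4-(benzyloxy)phenyl]propyl}chroman-7-ol
Conditions: Et3SiH (5 equiv), TFA (10 equiv), CH2Cl2, −20 → 0 °C; then aq. NaHCO3
Reagents that add atoms: none
Why: Ionic hydrogenation of a benzylic ether; acid ionises Cγ–O7 to a cation stabilised by the ortho-methoxy and para-benzyloxy groups of ring E, and the silane delivers hydride. The C2–O1 ether has only one ortho donor and a meta-oxygen, so it should ionise far more slowly at this temperature. Cα–H is not involved, and Cγ becomes a methylene.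

Step 15
Reactants: 19 (2S)-2-[5-(benzyloxy)-2-methoxyphenyl]-6-{(1R)-3-[4-(benzyloxy)-2-methoxyphenyl]-1-[4-(benzyloxy)phenyl]propyl}chroman-7-ol
Product: 20 (2S)-6-[(1R)-1-(4-hydroxyphenyl)-3-(4-hydroxy-2-methoxyphenyl)propyl]-2-(5-hydroxy-2-methoxyphenyl)chroman-7-ol
Conditions: H2 (1 atm), 10% Pd/C, EtOAc/MeOH, rt
Reagents that add atoms: none
Why: Catalytic hydrogenolysis of three aryl benzyl ethers under neutral conditions, which should leave the C2–O1 ether, the methyl ethers and both stereocentres untouched.

**Compound list**

1 | 2,4-dihydroxybenzaldehyde | O=Cc1ccc(O)cc1O | starting material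
2 | 4-(benzyloxy)-2-hydroxybenzaldehyde | O=Cc1ccc(OCc2ccccc2)cc1O | intermediate
3 | 1-(2,5-dihydroxyphenyl)ethanone (2,5-dihydroxyacetophenone) | CC(=O)c1cc(O)ccc1O | starting material
4 | 1-[5-(benzyloxy)-2-hydroxyphenyl]ethanone | CC(=O)c1cc(OCc2ccccc2)ccc1O | intermediate
5 | 1-[5-(benzyloxy)-2-methoxyphenyl]ethanone | CC(=O)c1cc(OCc2ccccc2)ccc1OC | intermediate
6 | (E)-3-[4-(benzyloxy)-2-hydroxyphenyl]-1-[5-(benzyloxy)-2-methoxyphenyl]prop-2-en-1-one | COc1ccc(OCc2ccccc2)cc1C(=O)/C=C/c1ccc(OCc2ccccc2)cc1O | intermediate
7 | 3-[4-(benzyloxy)-2-hydroxyphenyl]-1-[5-(benzyloxy)-2-methoxyphenyl]propan-1-one | COc1ccc(OCc2ccccc2)cc1C(=O)CCc1ccc(OCc2ccccc2)cc1O | intermediate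
8 | 5-(benzyloxy)-2-{(3R)-3-[5-(benzyloxy)-2-methoxyphenyl]-3-hydroxypropyl}phenol | O[C@H](CCc1ccc(OCc2ccccc2)cc1O)c1cc(OCc2ccccc2)ccc1OC | intermediate
9 | (2S)-7-(benzyloxy)-2-[5-(benzyloxy)-2-methoxyphenyl]chromane | c1cc2c(cc1OCc1ccccc1)O[C@H](c1cc(OCc3ccccc3)ccc1OC)CC2 | intermediate
10 | (2S)-7-(benzyloxy)-2-[5-(benzyloxy)-2-methoxyphenyl]chromane-6-carbaldehyde | O=Cc1cc2c(cc1OCc1ccccc1)O[C@H](c1cc(OCc3ccccc3)ccc1OC)CC2 | intermediate
11 | (2S)-2-[5-(benzyloxy)-2-methoxyphenyl]-7-hydroxychromane-6-carbaldehyde | O=Cc1cc2c(cc1O)O[C@H](c1cc(OCc3ccccc3)ccc1OC)CC2 | intermediate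
12 | 1-(benzyloxy)-4-bromobenzene | Brc1ccc(OCc2ccccc2)cc1 | starting material
13 | 4-(benzyloxy)phenylmagnesium bromide | Br[Mg]c1ccc(OCc2ccccc2)cc1 | intermediate
14 | (2S)-2-[5-(benzyloxy)-2-methoxyphenyl]-6-{[4-(benzyloxy)phenyl](hydroxy)methyl}chroman-7-ol, both carbinol epimers | OC(c1ccc(OCc2ccccc2)cc1)c1cc2c(cc1O)O[C@H](c1cc(OCc3ccccc3)ccc1OC)CC2 | intermediate
15 | 5-(benzyloxy)-2-ethenylphenol | C=Cc1ccc(OCc2ccccc2)cc1O | intermediate
16 | (2S,6E)-2-[5-(benzyloxy)-2-methoxyphenyl]-6-[4-(benzyloxy)benzylidene]-3,4-dihydro-2H-chromen-7(6H)-one (ortho-quinone methide) | O=C1C=C2O[C@H](c3cc(OCc4ccccc4)ccc3OC)CCC2=C/C1=C\c1ccc(OCc2ccccc2)cc1 | intermediate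
17 | (2S,4R,8S)-2-[4-(benzyloxy)-2-hydroxyphenyl]-8-[5-(benzyloxy)-2-methoxyphenyl]-4-[4-(benzyloxy)phenyl]-3,4,7,8-tetrahydro-2H,6H-pyrano[3,2-g]chromene | Oc1cc(OCc2ccccc2)ccc1[C@@H]1C[C@H](c2ccc(OCc4ccccc4)cc2)c2cc3c(cc2O1)O[C@H](c2cc(OCc4ccccc4)ccc2OC)CC3 | intermediate
18 | (2S,4R,8S)-2-[4-(benzyloxy)-2-methoxyphenyl]-8-[5-(benzyloxy)-2-methoxyphenyl]-4-[4-(benzyloxy)phenyl]-3,4,7,8-tetrahydro-2H,6H-pyrano[3,2-g]chromene | COc1cc(OCc2ccccc2)ccc1[C@@H]1C[C@H](c2ccc(OCc4ccccc4)cc2)c2cc3c(cc2O1)O[C@H](c2cc(OCc4ccccc4)ccc2OC)CC3 | intermediate
19 | (2S)-2-[5-(benzyloxy)-2-methoxyphenyl]-6-{(1R)-3-[4-(benzyloxy)-2-methoxyphenyl]-1-[4-(benzyloxy)phenyl]propyl}chroman-7-ol | COc1cc(OCc2ccccc2)ccc1CC[C@H](c1ccc(OCc2ccccc2)cc1)c1cc2c(cc1O)O[C@H](c1cc(OCc3ccccc3)ccc1OC)CC2 | intermediate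
20 | (2S)-6-[(1R)-1-(4-hydroxyphenyl)-3-(4-hydroxy-2-methoxyphenyl)propyl]-2-(5-hydroxy-2-methoxyphenyl)chroman-7-ol | COc1cc(O)ccc1CC[C@H](c1ccc(O)cc1)c1cc2c(cc1O)O[C@H](c1cc(O)ccc1OC)CC2 | target

**Step count and least certain steps**

Total step count: 15. Longest linear sequence: 13 steps (3 → 4 → 5 → 6 → 7 → 8 → 9 → 10 → 11 → 14 → 17 → 18 → 19 → 20; steps 2–10 and 12–15). Steps 1 and 11 form the side branch through 2, which also enters the main line at step 4.

Step 12 (key step). Most likely to go wrong: insufficient facial discrimination at Cα, because the methide carbon is flanked by a bulky bicyclic ring and an aryl group of similar size, and the sense and level of induction on this substituted system are extrapolated. A second risk is oligomerisation of the electron-rich vinylphenol, or self-condensation of the methide, outrunning the cycloaddition. The fallback sets out from 11 and comes back at 19. Commercial 1-[4-(benzyloxy)-2-hydroxyphenyl]ethanone is O-methylated (MeI, K2CO3, DMF) to 1-[4-(benzyloxy)-2-methoxyphenyl]ethanone F1. Claisen–Schmidt condensation of 11 with it (KOH, EtOH) should give the (E)-2-hydroxychalcone F2. A Hayashi–Miyaura 1,4-addition of 4-(benzyloxy)phenylboronic acid (Rh(acac)(C2H4)2, the enantiomer of BINAP required for the R centre, dioxane/H2O, 60 °C) would then set Cα and give the β,β-diaryl ketone F3. NaBH4 reduces this to the carbinol F4 (both epimers), whose 2,4-dioxygenated benzylic hydroxyl is removed with Et3SiH/TFA to reach 19.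

Step 14. Most likely to go wrong: competing ionisation of the C2–O1 ether (which also carries an ortho-methoxyaryl group), leading to over-reduction or loss of configuration at C2; or Friedel–Crafts capture of the Cγ cation outrunning hydride transfer, so that forcing becomes necessary. The fallback sets out from 18 and comes back at 20, and it replaces the cationic cleavage by an anionic one. Hydrogenolysis first (H2, Pd/C, EtOAc/MeOH) gives the triphenol (2S,4R,8S)-2-(4-hydroxy-2-methoxyphenyl)-8-(5-hydroxy-2-methoxyphenyl)-4-(4-hydroxyphenyl)-3,4,7,8-tetrahydro-2H,6H-pyrano[3,2-g]chromene F5. NaBH4 in aqueous NaOH/EtOH at 40–50 °C should then let the para-phenoxide of ring E expel O7 as a para-quinone methide, which borohydride reduces at Cγ. Ring B has its hydroxyl meta to C2 and cannot form a quinone methide, so C2–O1 is safe by mechanism.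

Step 9. Most likely to go wrong: loss of the ring B benzyl ether alongside the intended one, or Lewis acid opening of the pyran ring, whose O1 has become a better leaving group now that it is para to the formyl group. The fallback sets out from 10 and comes back at 11. Both benzyl ethers are removed by hydrogenolysis (H2, Pd/C, EtOAc, stopped after two equivalents so that the aldehyde is spared) to give (2S)-7-hydroxy-2-(5-hydroxy-2-methoxyphenyl)chromane-6-carbaldehyde F6. The ring B phenol is then re-benzylated (BnBr, K2CO3, acetone); the 7-OH is chelated to the formyl group and should stay free for the same reason as in step 2.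

Step 7. Most likely to go wrong: partial ionisation of the ortho-methoxybenzylic oxyphosphonium intermediate, which would erode the enantiomeric purity at C2; the ortho-methoxy group may also lower the selectivity of step 6. The fallback sets out from 7 and comes back at 9, bypassing steps 6 and 7. Acid-catalysed cyclodehydration (TsOH, PhMe, Dean–Stark) gives 7-(benzyloxy)-2-[5-(benzyloxy)-2-methoxyphenyl]-4H-chromene F7. Asymmetric hydrogenation of its C2=C3 bond with a cationic iridium phosphinooxazoline catalyst then sets C2 without any substitution at an ionisable carbon and does not cleave benzyl ethers. The catalyst is [Ir(cod)(L)]B[3,5-(CF3)2C6H3]4, with L = 4-tert-butyl-2-[2-(diphenylphosphanyl)phenyl]-4,5-dihydrooxazole (enantiomer chosen as required for 2S), under H2 (50 bar) in CH2Cl2.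

**Further compounds**

F1 | step 12 | 1-[4-(benzyloxy)-2-methoxyphenyl]ethanone | CC(=O)c1ccc(OCc2ccccc2)cc1OC
F2 | step 12 | (E)-1-[4-(benzyloxy)-2-methoxyphenyl]-3-{(2S)-2-[5-(benzyloxy)-2-methoxyphenyl]-7-hydroxychroman-6-yl}prop-2-en-1-one | COc1cc(OCc2ccccc2)ccc1C(=O)/C=C/c1cc2c(cc1O)O[C@H](c1cc(OCc3ccccc3)ccc1OC)CC2
F3 | step 12 | (3R)-1-[4-(benzyloxy)-2-methoxyphenyl]-3-[4-(benzyloxy)phenyl]-3-{(2S)-2-[5-(benzyloxy)-2-methoxyphenyl]-7-hydroxychroman-6-yl}propan-1-one | COc1cc(OCc2ccccc2)ccc1C(=O)C[C@H](c1ccc(OCc2ccccc2)cc1)c1cc2c(cc1O)O[C@H](c1cc(OCc3ccccc3)ccc1OC)CC2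
F4 | step 12 | (2S)-2-[5-(benzyloxy)-2-methoxyphenyl]-6-{(1R)-3-[4-(benzyloxy)-2-methoxyphenyl]-1-[4-(benzyloxy)phenyl]-3-hydroxypropyl}chroman-7-ol, both carbinol epimers | COc1cc(OCc2ccccc2)ccc1C(O)C[C@H](c1ccc(OCc2ccccc2)cc1)c1cc2c(cc1O)O[C@H](c1cc(OCc3ccccc3)ccc1OC)CC2
F5 | step 14 | (2S,4R,8S)-2-(4-hydroxy-2-methoxyphenyl)-8-(5-hydroxy-2-methoxyphenyl)-4-(4-hydroxyphenyl)-3,4,7,8-tetrahydro-2H,6H-pyrano[3,2-g]chromene | COc1cc(O)ccc1[C@@H]1C[C@H](c2ccc(O)cc2)c2cc3c(cc2O1)O[C@H](c2cc(O)ccc2OC)CC3
F6 | step 9 | (2S)-7-hydroxy-2-(5-hydroxy-2-methoxyphenyl)chromane-6-carbaldehyde | O=Cc1cc2c(cc1O)O[C@H](c1cc(O)ccc1OC)CC2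
F7 | step 7 | 7-(benzyloxy)-2-[5-(benzyloxy)-2-methoxyphenyl]-4H-chromene | COc1ccc(OCc2ccccc2)cc1C1=CCc2ccc(OCc3ccccc3)cc2O1
A1 | alternative 1 | α-diazo enone: (1E)-enone carrying the (R)-silyloxy-arylpropyl chain on the alkene terminus and the (R)-1,3-diarylpropyl group on the diazo carbon | COc1cc(OCc2ccccc2)ccc1CC[C@H](c1ccc(OCc2ccccc2)cc1)C(=[N+]=[N-])C(=O)/C=C/CC[C@@H](O[Si](C)(C)C(C)(C)C)c1cc(OCc2ccccc2)ccc1OC
A2 | alternative 1 | (triisopropylsilyloxy)acetylene | C#CO[Si](C(C)C)(C(C)C)C(C)C
A3 | alternative 1 | ring A phenol with free C8a–OH, C7 triisopropylsilyl ether and both side chains | COc1cc(OCc2ccccc2)ccc1CC[C@H](c1ccc(OCc2ccccc2)cc1)c1cc(CC[C@@H](O[Si](C)(C)C(C)(C)C)c2cc(OCc3ccccc3)ccc2OC)c(O)cc1O[Si](C(C)C)(C(C)C)C(C)C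
A4 | alternative 2 | (S)-1-aryl-prop-2-ynyl aryl ether of the 3-benzyloxy-4-[(R)-1,3-diarylpropyl]phenol | COc1cc(OCc2ccccc2)ccc1CC[C@H](c1ccc(OCc2ccccc2)cc1)c1ccc(cc1OCc1ccccc1)O[C@H](c1cc(OCc3ccccc3)ccc1OC)C#C
A5 | alternative 2 | (2S)-2-aryl-2H-chromene bearing the (R)-1,3-diarylpropyl group on C6 and a benzyl ether on O7 | COc1cc(OCc2ccccc2)ccc1CC[C@H](c1ccc(OCc2ccccc2)cc1)c1cc2c(cc1OCc1ccccc1)O[C@H](c1cc(OCc3ccccc3)ccc1OC)C=C2
A6 | alternative 3 | (6R)-6-[5-(benzyloxy)-2-methoxyphenyl]-6-[(tert-butyldimethylsilyl)oxy]hexan-2-one | CC(=O)CCC[C@@H](O[Si](C)(C)C(C)(C)C)c1cc(OCc2ccccc2)ccc1OC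
A7 | alternative 3 | methyl (3R)-5-[4-(benzyloxy)-2-methoxyphenyl]-3-[4-(benzyloxy)phenyl]-2-methylidenepentanoate | COc1cc(OCc2ccccc2)ccc1CC[C@H](c1ccc(OCc2ccccc2)cc1)C(=C)C(=O)OC
A8 | alternative 3 | 4,6-disubstituted cyclohexane-1,3-dione (ring carbons as epimer and enol mixture) | COc1cc(OCc2ccccc2)ccc1CC[C@H](c1ccc(OCc2ccccc2)cc1)C1CC(CC[C@@H](O[Si](C)(C)C(C)(C)C)c2cc(OCc3ccccc3)ccc2OC)C(=O)CC1=O
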